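**Plan**

- Locants follow the cyclonona[c]furan core (C1, O2, C3, C3a, C4–C10, C10a). The enabling feature is C10a, the ring-fusion carbon of the tetrahydrofuran, which lies between the oxygen-bearing C1 and the methylidene carbon C10. With C1 raised to a lactone carbonyl, C10a becomes an enolate carbon and C10 a 2-bromo-1-alkene carbon, so the C10–C10a bond can close the nine-membered ring by enolate alkenylation.
- Retrosynthetic cuts, in order: stearate C–O; dienyl C=C on C3; C1–O2 (tetrahydrofuran back to a γ-lactone via the 1,4-diol); C10–C10a (nine-membered ring); C7=C8 (Wittig); C3a–C10a together with C1 (two-carbon ynol ether unit onto a C3–C3a epoxide); C3=C3a back to a Morita–Baylis–Hillman adduct of a geraniol-derived aldehyde.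
- Forward order: acyclic chain, then the γ-lactone (five-membered ring first), then the nine-membered carbocycle (key step), then conversion of the lactone into the tetrahydrofuran, then diene and ester.
- Stereochemistry: C6 from Sharpless epoxidation of geraniol; C3 and C3a from a second Sharpless epoxidation and invertive epoxide opening; C10a in the key step (trans to C3a, thermodynamic control); (Z)-C7=C8 from a Wittig reaction; (E)-diene from a Horner–Wadsworth–Emmons reaction.

Key step: step 16

**Route**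

Step 1
Reactants: 1 geraniol
Product: 2 (2S,3S)-2,3-epoxygeraniol
Conditions: Ti(OiPr)4 (cat.), L-(+)-diethyl tartrate (cat.), t-BuOOH, 4 Å molecular sieves, CH2Cl2, −20 °C
Reagents that add atoms: tert-butyl hydroperoxide, CC(C)(C)OO
Why: Sharpless asymmetric epoxidation of the (E)-allylic alcohol, in which the L-(+)-tartrate titanium catalyst should deliver oxygen to one enantioface to set the (2S,3S) epoxide (its C3 is the future C6 carbinol carbon), leaving the isolated trisubstituted alkene untouched.

Step 2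
Reactants: 2 (2S,3S)-2,3-epoxygeraniol
Product: 4 (S)-linalool, via epoxy iodide 3 (not isolated)
Conditions: PPh3, I2, imidazole, THF, 0 °C; then Zn dust, EtOH, 60 °C
Reagents that add atoms: none
Why: Appel iodination of the primary alcohol followed by zinc-mediated reductive β-elimination (epoxide opening) transposes the oxygen to the tertiary allylic position without breaking the C–O bond at the stereocentre, so the (S) configuration should be carried over.

Step 3
Reactants: 4 (S)-linalool
Product: 5 (S)-linalool triethylsilyl ether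
Conditions: Et3SiOTf, 2,6-lutidine, CH2Cl2, −78 to 0 °C
Reagents that add atoms: triethylsilyl trifluoromethanesulfonate, CC[Si](CC)(CC)OS(=O)(=O)C(F)(F)F
Why: Silyl triflate silylation of the hindered tertiary alcohol, needed so that the aldehyde of step 4 does not close to a lactol.

Step 4
Reactants: 5 (S)-linalool triethylsilyl ether
Product: 6 (4S)-4-methyl-4-(triethylsilyloxy)hex-5-enal
Conditions: O3 (1 equiv, indicator-controlled), CH2Cl2/MeOH, −78 °C; then Me2S
Reagents that add atoms: ozone, [O-][O+]=O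
Why: Chemoselective ozonolysis, since the electron-rich trisubstituted alkene should react far faster than the vinyl group next to the quaternary silyloxy carbon.

Step 5
Reactants: 6 (4S)-4-methyl-4-(triethylsilyloxy)hex-5-enal
Product: 7 Morita–Baylis–Hillman adduct (both carbinol epimers)
Conditions: methyl acrylate (3 equiv), DABCO (1 equiv), 1,4-dioxane/H2O (1:1), rt
Reagents that add atoms: methyl acrylate, C=CC(=O)OC
Why: Morita–Baylis–Hillman reaction of an unhindered aliphatic aldehyde; the new carbinol centre is of no consequence because it is removed in step 6.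

Step 6
Reactants: 7 Morita–Baylis–Hillman adduct
Product: 8 (Z)-2-(bromomethyl)enoate
Conditions: N-bromosuccinimide, Me2S, CH2Cl2, 0 °C to rt
Reagents that add atoms: N-bromosuccinimide, O=C1CCC(=O)N1Br
Why: Corey–Kim-type activation of the allylic alcohol and SN2′ bromide attack should give the (Z)-2-(bromomethyl)alk-2-enoate, with the ester trans and the CH2Br cis to the chain, as is usual for such adducts.

Step 7
Reactants: 8 (Z)-2-(bromomethyl)enoate
Product: 9 (E)-2-(PMB-oxymethyl)enoate
Conditions: 4-methoxybenzyl alcohol, NaH, THF, 0 °C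
Reagents that add atoms: 4-methoxybenzyl alcohol, COc1ccc(CO)cc1
Why: Williamson etherification at the primary allylic bromide with retention of alkene geometry; any SN2′ ether should revert to the conjugated trisubstituted isomer by alkoxide addition–elimination.

Step 8
Reactants: 9 (E)-2-(PMB-oxymethyl)enoate
Product: 10 (Z)-allylic alcohol
Conditions: i-Bu2AlH, CH2Cl2, −78 °C; aqueous potassium sodium tartrate
Reagents that add atoms: none
Why: 1,2-Reduction of the enoate by i-Bu2AlH gives the allylic alcohol in which the free CH2OH is trans and the CH2OPMB cis to the chain.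

Step 9
Reactants: 10 (Z)-allylic alcohol
Product: 11 (2R,3S)-epoxy alcohol
Conditions: Ti(OiPr)4, L-(+)-diethyl tartrate, t-BuOOH, 4 Å molecular sieves, CH2Cl2, −20 °C
Reagents that add atoms: tert-butyl hydroperoxide, CC(C)(C)OO
Why: Reagent-controlled Sharpless asymmetric epoxidation of a 2,3-disubstituted allylic alcohol, setting the quaternary oxygen-bearing carbon (future C3) and the adjacent epoxide carbon (future C3a, still to be inverted).

Step 10
Reactants: 11 (2R,3S)-epoxy alcohol
Product: 13 hydroxy γ-lactone, via ynol ether diol 12 (not isolated)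
Conditions: ethoxyacetylene, n-BuLi, then Et2AlCl, toluene, −78 to 0 °C; add 11, 0 °C to rt; aqueous potassium sodium tartrate; then TsOH·H2O (cat.), THF/H2O, 0 °C
Reagents that add atoms: ethoxyacetylene, C#COCC; water, O
Why: Organoaluminium opening of a 2,3-epoxy alcohol by an alkynylalane at the distal, less substituted carbon with inversion sets C3a anti to the C3 oxygen, and mild acid hydration of the ynol ether followed by lactonisation onto the tertiary hydroxyl gives the five-membered lactone.

Step 11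
Reactants: 13 hydroxy γ-lactone
Product: 14 TBS-protected vinyl lactone
Conditions: t-BuMe2SiCl, imidazole, DMF, rt
Reagents that add atoms: tert-butyl(chloro)dimethylsilane, CC(C)(C)[Si](C)(C)Cl
Why: Standard silylation of the primary alcohol, protecting the future stearate position through the reductions.

Step 12
Reactants: 14 TBS-protected vinyl lactone
Product: 15 lactone aldehyde
Conditions: OsO4 (cat.), NaIO4, 2,6-lutidine, 1,4-dioxane/H2O, rt
Reagents that add atoms: sodium periodate, [Na+].[O-]I(=O)(=O)=O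
Why: Lemieux–Johnson oxidative cleavage of the only alkene gives the α-silyloxy aldehyde, which has no α-hydrogen and cannot epimerise.

Step 13
Reactants: 16 3-bromobut-3-en-1-ol
Product: 17 2-bromo-4-iodobut-1-ene
Conditions: PPh3, I2, imidazole, CH2Cl2, 0 °C
Reagents that add atoms: iodine, [I][I]
Why: Appel iodination of the primary alcohol; the vinylic bromide is inert.

Step 14
Reactants: 17 2-bromo-4-iodobut-1-ene
Product: 18 (3-bromobut-3-en-1-yl)triphenylphosphonium iodide
Conditions: PPh3, MeCN, reflux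
Reagents that add atoms: triphenylphosphine, c1ccc(cc1)P(c1ccccc1)c1ccccc1
Why: SN2 quaternisation of the phosphine at the primary iodide.

Step 15
Reactants: 15 lactone aldehyde; 18 (3-bromobut-3-en-1-yl)triphenylphosphonium iodide
Product: 20 (Z)-bromodiene lactone, via phosphorus ylide 19 (not isolated)
Conditions: 18, NaN(SiMe3)2, THF, −78 °C; then 15, −78 °C to rt
Reagents that add atoms: none
Why: Wittig olefination with a non-stabilised ylide under salt-free conditions should give the (Z)-C7=C8 alkene through the kinetically favoured cis-oxaphosphetane.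

Step 16
Reactants: 20 (Z)-bromodiene lactone
Product: 23 trans-fused nine-membered bicyclic lactone, via lithium enolate 21 (not isolated), via chlorozinc enolate 22 (not isolated)
Conditions: LiN(SiMe3)2, THF, −78 °C; ZnCl2, −78 to 0 °C; syringe-pump addition to Pd2(dba)3 (tris(dibenzylideneacetone)dipalladium, 10 mol%) and P(t-Bu)3 (20 mol%) in THF, 60 °C, final concentration about 0.002 M; then DBU, rt
Reagents that add atoms: none
Why: Proposed new method: oxidative addition of the C10–Br bond of the 2-bromo-1-alkene to zerovalent palladium, transmetalation with the tethered chlorozinc lactone enolate to a C-bound alkenylpalladium enolate, and C(sp2)–C(sp3) reductive elimination should form the C10–C10a bond. The closest known reaction types are the intermolecular palladium-catalysed α-alkenylation of ester and lactone enolates with vinyl bromides and the intramolecular α-alkenylation of ketone enolates that closes five- to seven-membered rings; here the same elementary steps are asked to close a nine-membered ring. The carbocycle closes in an exo mode (the methylidene carbon stays outside the ring) through a ten-membered palladacycle that contracts on reductive elimination. The new stereocentre C10a is α to the lactone carbonyl and stays epimerisable, so it is expected to settle under base equilibration in the trans ring fusion, in which the nine-membered ring spans two trans bonds of the five-membered ring as in the target. The step needs ring closure to outrun oligomerisation and Claisen self-condensation, which slow addition at high dilution, the less basic zinc enolate, the (Z)-C7=C8 alkene and the fully substituted C6 and C3 turn elements should secure. C- over O-alkenylation follows from reductive elimination at the C-bound palladium enolate.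

Step 17
Reactants: 23 trans-fused nine-membered bicyclic lactone
Product: 24 1,4-diol
Conditions: LiAlH4, THF, 0 °C
Reagents that add atoms: none
Why: Hydride reduction of the lactone to the primary/tertiary 1,4-diol, with silyl and PMB ethers and the alkenes inert.

Step 18
Reactants: 24 1,4-diol
Product: 26 tetrahydrofuran PMB ether, via primary tosylate 25 (not isolated)
Conditions: TsCl, pyridine, DMAP (cat.), CH2Cl2, 0 °C to rt; then 45 °C
Reagents that add atoms: none
Why: Selective sulfonylation of the primary hydroxyl and 5-exo-tet intramolecular Williamson etherification by the tertiary hydroxyl close the C1–O2 bond without touching any stereocentre.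

Step 19
Reactants: 26 tetrahydrofuran PMB ether
Product: 27 primary alcohol
Conditions: DDQ, CH2Cl2/pH 7 phosphate buffer, 0 °C
Reagents that add atoms: none
Why: Oxidative cleavage of the electron-rich 4-methoxybenzyl ether by DDQ under neutral conditions, which the silyl ethers and unconjugated alkenes should tolerate.

Step 20
Reactants: 27 primary alcohol
Product: 28 C3 aldehyde
Conditions: Dess–Martin periodinane, NaHCO3, CH2Cl2, 0 °C to rt
Reagents that add atoms: none
Why: Dess–Martin oxidation to an aldehyde on a quaternary carbon, which cannot epimerise.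

Step 21
Reactants: 28 C3 aldehyde
Product: 29 bis-silylated (E)-diene
Conditions: diethyl (3-methylbut-2-en-1-yl)phosphonate, n-BuLi, THF, −78 °C; then 28, −78 °C to rt
Reagents that add atoms: diethyl (3-methylbut-2-en-1-yl)phosphonate, CCOP(=O)(CC=C(C)C)OCC
Why: Horner–Wadsworth–Emmons olefination with an allylic phosphonate, in which α-attack (the γ-carbon is disubstituted) and the usual stereochemical course should give the (E)-alkene of the 4-methylpenta-1,3-dienyl group.

Step 22
Reactants: 29 bis-silylated (E)-diene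
Product: 30 diol
Conditions: Bu4NF, THF, rt
Reagents that add atoms: none
Why: Fluoride-mediated cleavage of both silyl ethers under non-acidic conditions, which spares the tertiary allylic alcohol and the dienyl ether.

Step 23
Reactants: 30 diol
Product: 31 target stearate
Conditions: octadecanoyl chloride (1.05 equiv), pyridine, CH2Cl2, 0 °C
Reagents that add atoms: octadecanoyl chloride, CCCCCCCCCCCCCCCCCC(=O)Cl
Why: Chemoselective acylation of the primary hydroxyl, the tertiary allylic alcohol being too hindered to react.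

**Compound list**

1 | geraniol, (2E)-3,7-dimethylocta-2,6-dien-1-ol | CC(C)=CCC/C(C)=C/CO | starting material
2 | [(2S,3S)-3-methyl-3-(4-methylpent-3-en-1-yl)oxiran-2-yl]methanol | CC(C)=CCC[C@]1(C)O[C@H]1CO | intermediate
3 | (2R,3S)-2-(iodomethyl)-3-methyl-3-(4-methylpent-3-en-1-yl)oxirane | CC(C)=CCC[C@]1(C)O[C@H]1CI | intermediate
4 | (3S)-3,7-dimethylocta-1,6-dien-3-ol, (S)-linalool | CC(C)=CCC[C@](C)(O)C=C | intermediate
5 | triethyl{[(3S)-3,7-dimethylocta-1,6-dien-3-yl]oxy}silane | CC(C)=CCC[C@](C)(O[Si](CC)(CC)CC)C=C | intermediate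
6 | (4S)-4-methyl-4-[(triethylsilyl)oxy]hex-5-enal | O=CCC[C@](C)(O[Si](CC)(CC)CC)C=C | intermediate
7 | methyl (6S)-3-hydroxy-6-methyl-2-methylidene-6-[(triethylsilyl)oxy]oct-7-enoate (both C3 epimers) | C=C(C(=O)OC)C(O)CC[C@](C)(O[Si](CC)(CC)CC)C=C | intermediate
8 | methyl (2Z,6S)-2-(bromomethyl)-6-methyl-6-[(triethylsilyl)oxy]octa-2,7-dienoate | COC(=O)/C(CBr)=C/CC[C@](C)(O[Si](CC)(CC)CC)C=C | intermediate
9 | methyl (2E,6S)-2-{[(4-methoxyphenyl)methoxy]methyl}-6-methyl-6-[(triethylsilyl)oxy]octa-2,7-dienoate | COC(=O)/C(COCc1ccc(OC)cc1)=C/CC[C@](C)(O[Si](CC)(CC)CC)C=C | intermediate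
10 | (2Z,6S)-2-{[(4-methoxyphenyl)methoxy]methyl}-6-methyl-6-[(triethylsilyl)oxy]octa-2,7-dien-1-ol | OC/C(COCc1ccc(OC)cc1)=C/CC[C@](C)(O[Si](CC)(CC)CC)C=C | intermediate
11 | [(2R,3S)-2-{[(4-methoxyphenyl)methoxy]methyl}-3-{(3S)-3-methyl-3-[(triethylsilyl)oxy]pent-4-en-1-yl}oxiran-2-yl]methanol | OC[C@]1(COCc2ccc(OC)cc2)O[C@H]1CC[C@](C)(O[Si](CC)(CC)CC)C=C | intermediate
12 | (2R,3S,6S)-3-(ethoxyethynyl)-2-{[(4-methoxyphenyl)methoxy]methyl}-6-methyl-6-[(triethylsilyl)oxy]oct-7-ene-1,2-diol | CCOC#C[C@H](CC[C@](C)(O[Si](CC)(CC)CC)C=C)[C@@](O)(CO)COCc1ccc(OC)cc1 | intermediate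
13 | (4S,5R)-5-(hydroxymethyl)-5-{[(4-methoxyphenyl)methoxy]methyl}-4-{(3S)-3-methyl-3-[(triethylsilyl)oxy]pent-4-en-1-yl}oxolan-2-one | O=C1C[C@H](CC[C@](C)(O[Si](CC)(CC)CC)C=C)[C@@](CO)(COCc2ccc(OC)cc2)O1 | intermediate
14 | (4S,5S)-5-({[tert-butyl(dimethyl)silyl]oxy}methyl)-5-{[(4-methoxyphenyl)methoxy]methyl}-4-{(3S)-3-methyl-3-[(triethylsilyl)oxy]pent-4-en-1-yl}oxolan-2-one | O=C1C[C@H](CC[C@](C)(O[Si](CC)(CC)CC)C=C)[C@@](CO[Si](C)(C)C(C)(C)C)(COCc2ccc(OC)cc2)O1 | intermediate
15 | (2S)-4-[(2S,3S)-2-({[tert-butyl(dimethyl)silyl]oxy}methyl)-2-{[(4-methoxyphenyl)methoxy]methyl}-5-oxooxolan-3-yl]-2-methyl-2-[(triethylsilyl)oxy]butanal | O=C1C[C@H](CC[C@](C)(O[Si](CC)(CC)CC)C=O)[C@@](CO[Si](C)(C)C(C)(C)C)(COCc2ccc(OC)cc2)O1 | intermediate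
16 | 3-bromobut-3-en-1-ol | OCCC(Br)=C | starting material
17 | 2-bromo-4-iodobut-1-ene | ICCC(Br)=C | intermediate
18 | (3-bromobut-3-en-1-yl)triphenylphosphonium iodide | [I-].C=C(Br)CC[P+](c1ccccc1)(c1ccccc1)c1ccccc1 | intermediate
19 | (3-bromobut-3-en-1-ylidene)triphenyl-λ5-phosphane | C=C(Br)CC=P(c1ccccc1)(c1ccccc1)c1ccccc1 | intermediate
20 | (4S,5S)-4-{(3S,4Z)-7-bromo-3-methyl-3-[(triethylsilyl)oxy]octa-4,7-dien-1-yl}-5-({[tert-butyl(dimethyl)silyl]oxy}methyl)-5-{[(4-methoxyphenyl)methoxy]methyl}oxolan-2-one | O=C1C[C@H](CC[C@](C)(O[Si](CC)(CC)CC)/C=C\CC(Br)=C)[C@@](CO[Si](C)(C)C(C)(C)C)(COCc2ccc(OC)cc2)O1 | intermediate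
21 | lithium enolate of 20: lithium (4S,5S)-4-{(3S,4Z)-7-bromo-3-methyl-3-[(triethylsilyl)oxy]octa-4,7-dien-1-yl}-5-({[tert-butyl(dimethyl)silyl]oxy}methyl)-5-{[(4-methoxyphenyl)methoxy]methyl}-4,5-dihydrofuran-2-olate | [Li]OC1=C[C@H](CC[C@](C)(O[Si](CC)(CC)CC)/C=C\CC(Br)=C)[C@@](CO[Si](C)(C)C(C)(C)C)(COCc2ccc(OC)cc2)O1 | intermediate
22 | chlorozinc enolate of 20 (O-bound ClZn in place of Li in 21) | Cl[Zn]OC1=C[C@H](CC[C@](C)(O[Si](CC)(CC)CC)/C=C\CC(Br)=C)[C@@](CO[Si](C)(C)C(C)(C)C)(COCc2ccc(OC)cc2)O1 | intermediate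
23 | (3S,3aS,6S,7Z,10aR)-3-({[tert-butyl(dimethyl)silyl]oxy}methyl)-3-{[(4-methoxyphenyl)methoxy]methyl}-6-methyl-10-methylidene-6-[(triethylsilyl)oxy]-3,3a,4,5,6,9,10,10a-octahydro-1H-cyclonona[c]furan-1-one | C=C1C/C=C\[C@@](C)(O[Si](CC)(CC)CC)CC[C@H]2[C@H]1C(=O)O[C@@]2(COCc3ccc(OC)cc3)CO[Si](C)(C)C(C)(C)C | intermediate
24 | (2S)-1-{[tert-butyl(dimethyl)silyl]oxy}-2-{(1S,2R,5Z,7S)-2-(hydroxymethyl)-7-methyl-3-methylidene-7-[(triethylsilyl)oxy]cyclonon-5-en-1-yl}-3-[(4-methoxyphenyl)methoxy]propan-2-ol | C=C1C/C=C\[C@@](C)(O[Si](CC)(CC)CC)CC[C@H]([C@](O)(COCc2ccc(OC)cc2)CO[Si](C)(C)C(C)(C)C)[C@H]1CO | intermediate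
25 | 4-methylbenzenesulfonate of the ring CH2OH group of 24 (tertiary hydroxyl free) | C=C1C/C=C\[C@@](C)(O[Si](CC)(CC)CC)CC[C@H]([C@](O)(COCc2ccc(OC)cc2)CO[Si](C)(C)C(C)(C)C)[C@H]1COS(=O)(=O)c1ccc(C)cc1 | intermediate
26 | tert-butyl{[(3S,3aS,6S,7Z,10aR)-3-{[(4-methoxyphenyl)methoxy]methyl}-6-methyl-10-methylidene-6-[(triethylsilyl)oxy]-3,3a,4,5,6,9,10,10a-octahydro-1H-cyclonona[c]furan-3-yl]methoxy}dimethylsilane | C=C1C/C=C\[C@@](C)(O[Si](CC)(CC)CC)CC[C@H]2[C@H]1CO[C@@]2(COCc3ccc(OC)cc3)CO[Si](C)(C)C(C)(C)C | intermediate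
27 | [(3S,3aS,6S,7Z,10aR)-3-({[tert-butyl(dimethyl)silyl]oxy}methyl)-6-methyl-10-methylidene-6-[(triethylsilyl)oxy]-3,3a,4,5,6,9,10,10a-octahydro-1H-cyclonona[c]furan-3-yl]methanol | C=C1C/C=C\[C@@](C)(O[Si](CC)(CC)CC)CC[C@H]2[C@H]1CO[C@@]2(CO)CO[Si](C)(C)C(C)(C)C | intermediate
28 | (3R,3aS,6S,7Z,10aR)-3-({[tert-butyl(dimethyl)silyl]oxy}methyl)-6-methyl-10-methylidene-6-[(triethylsilyl)oxy]-3,3a,4,5,6,9,10,10a-octahydro-1H-cyclonona[c]furan-3-carbaldehyde | C=C1C/C=C\[C@@](C)(O[Si](CC)(CC)CC)CC[C@H]2[C@H]1CO[C@@]2(C=O)CO[Si](C)(C)C(C)(C)C | intermediate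
29 | tert-butyldimethyl{[(3R,3aS,6S,7Z,10aR)-6-methyl-10-methylidene-3-[(1E)-4-methylpenta-1,3-dien-1-yl]-6-[(triethylsilyl)oxy]-3,3a,4,5,6,9,10,10a-octahydro-1H-cyclonona[c]furan-3-yl]methoxy}silane | C=C1C/C=C\[C@@](C)(O[Si](CC)(CC)CC)CC[C@H]2[C@H]1CO[C@@]2(/C=C/C=C(C)C)CO[Si](C)(C)C(C)(C)C | intermediate
30 | (3R,3aS,6S,7Z,10aR)-3-(hydroxymethyl)-6-methyl-10-methylidene-3-[(1E)-4-methylpenta-1,3-dien-1-yl]-3,3a,4,5,6,9,10,10a-octahydro-1H-cyclonona[c]furan-6-ol | C=C1C/C=C\[C@@](C)(O)CC[C@H]2[C@H]1CO[C@@]2(/C=C/C=C(C)C)CO | intermediate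
31 | [(3R,3aS,6S,7Z,10aR)-6-hydroxy-6-methyl-10-methylidene-3-[(1E)-4-methylpenta-1,3-dien-1-yl]-3,3a,4,5,6,9,10,10a-octahydro-1H-cyclonona[c]furan-3-yl]methyl octadecanoate | C=C1C/C=C\[C@@](C)(O)CC[C@H]2[C@H]1CO[C@@]2(/C=C/C=C(C)C)COC(=O)CCCCCCCCCCCCCCCCC | target

**Step count and risks**

Total step count: 23. Longest linear sequence: 21 steps (geraniol to the target, steps 1–12 and 15–23); steps 13–14 prepare the phosphonium salt.

Steps most likely to fail:

1. Step 16 (Proposed new method). Medium-ring reductive elimination may lose to oligomerisation, protodebromination or β-hydride loss from the alkenylpalladium intermediate, or the ring may close with the cis fusion. The fallback sets out from 14 and comes back at 23. The lithium enolate of 14 (LiN(SiMe3)2, toluene) would be alkenylated intermolecularly under Pd2(dba)3/P(t-Bu)3 catalysis with 2-bromopenta-1,4-diene F1, prepared from 2,3-dibromopropene and CH2=CHMgBr with CuI. The electrophile should enter anti to the C4 side chain to give the trans-3,4-disubstituted lactone F2. Ring-closing metathesis between the two monosubstituted vinyl groups of F2 (second-generation Grubbs catalyst, toluene, 80 °C, high dilution) would then form the (Z)-C7=C8 bond and return to 23. Steps 12–15 then become unnecessary.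

2. Step 10. Lewis-acid-assisted opening at the fully substituted epoxide carbon, or lactonisation onto the primary instead of the tertiary hydroxyl, may compete. The fallback sets out from 11 and comes back at 13. SN2 opening with sodium dimethyl malonate (NaOMe, MeOH, reflux) at the less substituted epoxide carbon, with lactonisation of the tertiary alkoxide in the same flask, would give the α-methoxycarbonyl lactone F3. Krapcho dealkoxycarbonylation (LiCl, wet DMSO, 140 °C) then returns to 13.

3. Step 15. The bromo-substituted ylide may decompose by elimination, or Z-selectivity may erode at the hindered α-silyloxy aldehyde. The fallback sets out from 15 and comes back at 20. Seyferth–Gilbert homologation with dimethyl (1-diazo-2-oxopropyl)phosphonate (K2CO3, MeOH) would give the terminal alkyne F4. Copper-mediated coupling with 2,3-dibromopropene (CuI, K2CO3, NaI, DMF) would give the skipped enyne F5. Cis-selective semihydrogenation (H2, Pd/CaCO3 poisoned with Pb(OAc)2, quinoline) then returns to 20.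

**Further compounds**

F1 | step 16 | 2-bromopenta-1,4-diene | C=CCC(Br)=C
F2 | step 16 | (3R,4S,5S)-5-({[tert-butyl(dimethyl)silyl]oxy}methyl)-5-{[(4-methoxyphenyl)methoxy]methyl}-4-{(3S)-3-methyl-3-[(triethylsilyl)oxy]pent-4-en-1-yl}-3-(penta-1,4-dien-2-yl)oxolan-2-one | O=C1[C@@H](C(=C)CC=C)[C@H](CC[C@](C)(O[Si](CC)(CC)CC)C=C)[C@@](CO[Si](C)(C)C(C)(C)C)(COCc2ccc(OC)cc2)O1
F3 | step 10 | methyl (4S,5R)-5-(hydroxymethyl)-5-{[(4-methoxyphenyl)methoxy]methyl}-4-{(3S)-3-methyl-3-[(triethylsilyl)oxy]pent-4-en-1-yl}-2-oxooxolane-3-carboxylate (C3 epimers) | O=C1C(C(=O)OC)[C@H](CC[C@](C)(O[Si](CC)(CC)CC)C=C)[C@@](CO)(COCc2ccc(OC)cc2)O1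
F4 | step 15 | (4S,5S)-5-({[tert-butyl(dimethyl)silyl]oxy}methyl)-5-{[(4-methoxyphenyl)methoxy]methyl}-4-{(3S)-3-methyl-3-[(triethylsilyl)oxy]pent-4-yn-1-yl}oxolan-2-one | O=C1C[C@H](CC[C@](C)(O[Si](CC)(CC)CC)C#C)[C@@](CO[Si](C)(C)C(C)(C)C)(COCc2ccc(OC)cc2)O1
F5 | step 15 | (4S,5S)-4-{(3S)-7-bromo-3-methyl-3-[(triethylsilyl)oxy]oct-7-en-4-yn-1-yl}-5-({[tert-butyl(dimethyl)silyl]oxy}methyl)-5-{[(4-methoxyphenyl)methoxy]methyl}oxolan-2-one | O=C1C[C@H](CC[C@](C)(O[Si](CC)(CC)CC)C#CCC(Br)=C)[C@@](CO[Si](C)(C)C(C)(C)C)(COCc2ccc(OC)cc2)O1
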